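**Retrosynthetic overview**

1. Drimane locants are used throughout: ring A = C1–C5/C10 (C3 ketone, C4 gem-dimethyl), ring B = C5–C10 (C6–OAc, C7=C8–CH3, C9–C11H2–O-coumarin, C10–CH3). The C6 acetate is installed last by stereoconvergent allylic acetolysis of the 6-alcohol, which comes from the 3,6-dione (Δ7-enone).
2. The enone comes from hydrolytic unzipping of a caged cycloadduct (enol ether hydrolysis, β-elimination of a bridging carboxylate, decarboxylation). Key disconnection: C5–C10 and C8–C9, made together by an intramolecular Diels–Alder reaction of a 2-pyrone (pyrone positions 3–6 = C5–C8) with the (E)-trisubstituted alkene C9=C10, so rings A and B form in one step.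
3. Enabling feature: ring B carries O at C6, H at C7 and CH3 at C8, which is the substitution pattern of 4-hydroxy-6-methyl-2-pyrone. The C3 oxygen is 1,4 to C6 across the quaternary C4, so at the alcohol level it can be tied to C6 as a five-membered cyclic enol ether that fixes the face and orientation of the cycloaddition.
4. The cycloaddition precursor comes from a C3 ketone; CBS reduction sets C3, the only reagent-controlled stereocentre, which is re-oxidised at the end. The ketone is made by alkylating a pyronyl methyl ketone (O-prenylation, Claisen, Wacker on the pyrone) with an umbelliferone-bearing allylic bromide.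
5. Ring order: coumarin and pyrone rings are bought; then the temporary dihydrofuran ring; then rings A and B together (the pyrone carbons become ring B, its carbonyl carbon leaves as CO2).

Key step: step 8

**Step 1**
Reactants: 1 umbelliferone (7-hydroxy-2H-chromen-2-one); 2 (2E)-1,4-dibromo-2-methylbut-2-ene
Product: 3 7-{[(2E)-4-bromo-3-methylbut-2-en-1-yl]oxy}-2H-chromen-2-one
Conditions: 2 (3 equiv), K2CO3, acetone, 25 °C
Reagents that add atoms: none
Why: Williamson etherification (SN2): the phenoxide should displace the prenyl-type bromide (CH2Br on the CH= carbon, activated by γ,γ-disubstitution and unhindered) in preference to the methallyl-type bromide next to the methyl-bearing carbon, which is kept for step 5; the E geometry is untouched and excess 2 suppresses the bis-ether.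

**Step 2**
Reactants: 4 4-hydroxy-6-methyl-2H-pyran-2-one; 5 3-methylbut-2-en-1-ol
Product: 6 6-methyl-4-[(3-methylbut-2-en-1-yl)oxy]-2H-pyran-2-one
Conditions: PPh3, diisopropyl azodicarboxylate, THF, 0 → 25 °C
Reagents that add atoms: none
Why: Mitsunobu O-alkylation: the acidic 4-hydroxyl (a vinylogous carboxylic acid) is alkylated by the activated primary allylic alcohol to give the 4-alkoxy-2-pyrone.

**Step 3**
Reactants: 6 6-methyl-4-[(3-methylbut-2-en-1-yl)oxy]-2H-pyran-2-one
Product: 8 4-methoxy-6-methyl-3-(2-methylbut-3-en-2-yl)-2H-pyran-2-one, via enol 7 (not isolated)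
Conditions: PhMe, 120 °C (sealed tube); then Me2SO4, K2CO3, acetone, 56 °C
Reagents that add atoms: dimethyl sulfate, COS(=O)(=O)OC
Why: Claisen [3,3] rearrangement across the O–C4=C3 enol ether of the pyrone moves the allyl unit to pyrone C3 with allylic inversion, creating the gem-dimethyl quaternary carbon (C4 of the target) with a vinyl group; O-methylation of the liberated enol in the same flask prevents its addition to the vinyl group and installs the leaving group needed in step 7.

**Step 4**
Reactants: 8 4-methoxy-6-methyl-3-(2-methylbut-3-en-2-yl)-2H-pyran-2-one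
Product: 9 4-methoxy-6-methyl-3-(2-methyl-3-oxobutan-2-yl)-2H-pyran-2-one
Conditions: PdCl2 (10 mol %), CuCl (20 mol %), O2 (1 atm), DMF/H2O 7:1, 25 °C
Reagents that add atoms: water, O
Why: Tsuji–Wacker oxidation: Markovnikov oxypalladation of the only alkene, a monosubstituted vinyl group, gives the methyl ketone whose carbonyl carbon is C3 of the target.

**Step 5**
Reactants: 9 4-methoxy-6-methyl-3-(2-methyl-3-oxobutan-2-yl)-2H-pyran-2-one; 3 7-{[(2E)-4-bromo-3-methylbut-2-en-1-yl]oxy}-2H-chromen-2-one
Product: 10 4-methoxy-6-methyl-3-{(6E)-2,6-dimethyl-3-oxo-8-[(2-oxo-2H-chromen-7-yl)oxy]oct-6-en-2-yl}-2H-pyran-2-one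
Conditions: LiN(SiMe3)2 (1.05 equiv), THF, −78 °C; then 3, −78 → −20 °C
Reagents that add atoms: none
Why: Enolate alkylation (SN2): the methyl ketone, enolisable only at its methyl group and expected to be more acidic than the vinylogous pyrone methyl, is deprotonated and alkylated by the primary allylic bromide, joining C2 to C1 and bringing in C9–C11 with the E alkene and the coumarin ether in place.

**Step 6**
Reactants: 10 4-methoxy-6-methyl-3-{(6E)-2,6-dimethyl-3-oxo-8-[(2-oxo-2H-chromen-7-yl)oxy]oct-6-en-2-yl}-2H-pyran-2-one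
Product: 11 3-{(3S,6E)-3-hydroxy-2,6-dimethyl-8-[(2-oxo-2H-chromen-7-yl)oxy]oct-6-en-2-yl}-4-methoxy-6-methyl-2H-pyran-2-one
Conditions: (R)-2-methyl-CBS-oxazaborolidine (20 mol %), catecholborane (1.5 equiv), PhMe, −78 → −40 °C; then MeOH, aq. NaHCO3
Reagents that add atoms: none
Why: Corey–Bakshi–Shibata reduction: the catalyst differentiates the quaternary carbon (large) from the CH2 chain (small), so the (R)-catalyst should give the (S)-carbinol, the single reagent-controlled stereocentre of the route; catecholborane should leave the alkene and both lactones alone.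

**Step 7**
Reactants: 11 3-{(3S,6E)-3-hydroxy-2,6-dimethyl-8-[(2-oxo-2H-chromen-7-yl)oxy]oct-6-en-2-yl}-4-methoxy-6-methyl-2H-pyran-2-one
Product: 12 (2S)-3,3,6-trimethyl-2-{(3E)-3-methyl-5-[(2-oxo-2H-chromen-7-yl)oxy]pent-3-en-1-yl}-2,3-dihydro-4H-furo[3,2-c]pyran-4-one
Conditions: PPTS (10 mol %), PhMe, 80 °C, 4 Å molecular sieves
Reagents that add atoms: none
Why: Acid-catalysed vinylogous transetherification: the hydroxyl adds to the methoxy-bearing carbon of the O-protonated pyrone (a 5-exo attack on a pyrylium-type C=O+ unit, helped by the gem-dimethyl group) and methanol is lost, tying the C3 oxygen to the future C6 in a five-membered ring without breaking the C3–O bond, so the configuration is retained.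

**Step 8**
Reactants: 12 (2S)-3,3,6-trimethyl-2-{(3E)-3-methyl-5-[(2-oxo-2H-chromen-7-yl)oxy]pent-3-en-1-yl}-2,3-dihydro-4H-furo[3,2-c]pyran-4-one
Product: 13 caged cycloadduct (2-oxabicyclo[2.2.2]oct-5-en-3-one with the lactone carbonyl on C5 and the lactone oxygen on C8, ring A fused along C5–C10, tetrahydrofuran bridge C3–O–C6 retained, C6=C7 enol ether; one diastereomer, configuration as in the SMILES)
Conditions: PhMe (0.01 M), BHT (cat.), 130 °C, sealed tube
Reagents that add atoms: none
Why: Thermal intramolecular Diels–Alder reaction: the 4-alkoxy-2-pyrone is the diene (pyrone positions 3 and 6 are C5 and C8 of the target) and the tethered (E)-trisubstituted alkene C9=C10 is the dienophile, so C5–C10 and C8–C9 form in one asynchronous concerted event, with the unhindered C8–C9 bond leading and the congested C5–C10 bond closing last. The closest known reaction type is the intramolecular Diels–Alder reaction of 4-alkoxy-2-pyrones with unactivated trisubstituted alkenes, which builds an all-carbon quaternary centre near 100 °C and stops at the bicyclo[2.2.2] lactone. Ring A closes through C5–C10 as a type 1 closure over the four-atom tether C4–C3–C2–C1 (six-membered chair with the C3–O bond axial), and ring B closes as the new cyclohexene of the bicyclo[2.2.2]octene (C5–C8 from the pyrone, C9 and C10 from the alkene). C9 and C10 are set relative to each other by suprafacial addition to the E alkene (C10–CH3 cis to C11) and in the absolute sense by C3, because the fused dihydrofuran ring holds C2 on one face of the pyrone and on the C6 side of C5, so the alkene can reach only that face and only with C1 over the enol ether bridge; C5 and C8 are formed as bridgeheads and are erased in step 9. The step needs π-facial and orientational selectivity (secured by the temporary ring rather than by a conformational preference), chemoselectivity over the coumarin C3=C4 bond (a poor, remote dienophile) and over aromatic Claisen rearrangement of the allyl aryl ether (expected to be slower at 130 °C and impossible once the alkene is consumed). Loss of CO2 from 13 is not expected, since it would place a double bond at a bridgehead of the oxabicyclo[3.2.1] unit; the carboxyl carbon is removed in step 9 instead.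

**Step 9**
Reactants: 13 caged cycloadduct
Product: 16 7-{[(1R,4aS,6S,8aS)-6-hydroxy-2,5,5,8a-tetramethyl-4-oxo-1,4,4a,5,6,7,8,8a-octahydronaphthalen-1-yl]methoxy}-2H-chromen-2-one, via keto lactone 14 (not isolated), via keto acid 15 (not isolated)
Conditions: 1 M HCl, THF, 40 °C
Reagents that add atoms: water, O
Why: Aqueous acid should hydrolyse the cyclic enol ether (protonation at C7, hemiketal collapse) to the C6 ketone and free the C3 hydroxyl (14); the bridging carboxylate, now β to the ketone on the tertiary C8, is expelled by β-elimination to give the Δ7-enone β-keto acid 15, which decarboxylates, the enol being protonated at C5 on the face opposite the axial C4 and C10 methyl groups to give the trans-fused decalin (substrate control, also the thermodynamic outcome).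

**Step 10**
Reactants: 16 7-{[(1R,4aS,6S,8aS)-6-hydroxy-2,5,5,8a-tetramethyl-4-oxo-1,4,4a,5,6,7,8,8a-octahydronaphthalen-1-yl]methoxy}-2H-chromen-2-one
Product: 17 7-{[(1R,4aS,8aS)-2,5,5,8a-tetramethyl-4,6-dioxo-1,4,4a,5,6,7,8,8a-octahydronaphthalen-1-yl]methoxy}-2H-chromen-2-one
Conditions: Dess–Martin periodinane, CH2Cl2, 25 °C
Reagents that add atoms: none
Why: Dess–Martin oxidation of the secondary (axial, neopentyl) alcohol returns C3 to the ketone level of the target and removes the stereocentre that has done its work; the enone and the aryl ether are inert.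

**Step 11**
Reactants: 17 7-{[(1R,4aS,8aS)-2,5,5,8a-tetramethyl-4,6-dioxo-1,4,4a,5,6,7,8,8a-octahydronaphthalen-1-yl]methoxy}-2H-chromen-2-one
Product: 18 7-{[(1R,4S,4aS,8aS)-4-hydroxy-2,5,5,8a-tetramethyl-6-oxo-1,4,4a,5,6,7,8,8a-octahydronaphthalen-1-yl]methoxy}-2H-chromen-2-one
Conditions: NaBH4 (1.0 equiv), CeCl3·7H2O (1.0 equiv), MeOH/THF, −78 °C
Reagents that add atoms: none
Why: Luche reduction: 1,2-hydride delivery to the enone carbonyl from the open face (anti to the axial C4 and C10 methyl groups) should give the axial 6-alcohol; at −78 °C the cerium-activated enone should be reduced faster than the hindered saturated C3 ketone, and the C6 configuration is corrected in step 12.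

**Step 12**
Reactants: 18 7-{[(1R,4S,4aS,8aS)-4-hydroxy-2,5,5,8a-tetramethyl-6-oxo-1,4,4a,5,6,7,8,8a-octahydronaphthalen-1-yl]methoxy}-2H-chromen-2-one
Product: 19 7-{[(1R,4R,4aS,8aS)-4-acetoxy-2,5,5,8a-tetramethyl-6-oxo-1,4,4a,5,6,7,8,8a-octahydronaphthalen-1-yl]methoxy}-2H-chromen-2-one
Conditions: AcOH, TsOH·H2O (5 mol %), 25 °C
Reagents that add atoms: acetic acid, CC(=O)O
Why: SN1 allylic acetolysis: the strained axial allylic alcohol should ionise to the C6–C7–C8 allyl cation, which acetic acid captures at C6 from the unhindered face (anti to the axial C4 and C10 methyl groups) to give the equatorial secondary acetate with the trisubstituted C7=C8 bond; this is both the kinetic and the thermodynamic product (a tertiary C8 acetate would re-ionise), so either C6 epimer of 18 converges on the target.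

**Compound list**

1 | umbelliferone (7-hydroxy-2H-chromen-2-one) | Oc1ccc2ccc(=O)oc2c1 | starting material
2 | (2E)-1,4-dibromo-2-methylbut-2-ene | BrC/C(C)=C/CBr | starting material
3 | 7-{[(2E)-4-bromo-3-methylbut-2-en-1-yl]oxy}-2H-chromen-2-one | BrC/C(C)=C/COc1ccc2ccc(=O)oc2c1 | intermediate
4 | 4-hydroxy-6-methyl-2H-pyran-2-one | CC1=CC(O)=CC(=O)O1 | starting material
5 | 3-methylbut-2-en-1-ol | CC(C)=CCO | starting material
6 | 6-methyl-4-[(3-methylbut-2-en-1-yl)oxy]-2H-pyran-2-one | CC(C)=CCOC1=CC(=O)OC(C)=C1 | intermediate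
7 | 4-hydroxy-6-methyl-3-(2-methylbut-3-en-2-yl)-2H-pyran-2-one (enol, not isolated) | CC1=CC(O)=C(C(C)(C)C=C)C(=O)O1 | intermediate
8 | 4-methoxy-6-methyl-3-(2-methylbut-3-en-2-yl)-2H-pyran-2-one | COC1=C(C(C)(C)C=C)C(=O)OC(C)=C1 | intermediate
9 | 4-methoxy-6-methyl-3-(2-methyl-3-oxobutan-2-yl)-2H-pyran-2-one | COC1=C(C(C)(C)C(C)=O)C(=O)OC(C)=C1 | intermediate
10 | 4-methoxy-6-methyl-3-{(6E)-2,6-dimethyl-3-oxo-8-[(2-oxo-2H-chromen-7-yl)oxy]oct-6-en-2-yl}-2H-pyran-2-one | COC1=C(C(C)(C)C(=O)CC/C(C)=C/COc2ccc3ccc(=O)oc3c2)C(=O)OC(C)=C1 | intermediate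
11 | 3-{(3S,6E)-3-hydroxy-2,6-dimethyl-8-[(2-oxo-2H-chromen-7-yl)oxy]oct-6-en-2-yl}-4-methoxy-6-methyl-2H-pyran-2-one | COC1=C(C(C)(C)[C@@H](O)CC/C(C)=C/COc2ccc3ccc(=O)oc3c2)C(=O)OC(C)=C1 | intermediate
12 | (2S)-3,3,6-trimethyl-2-{(3E)-3-methyl-5-[(2-oxo-2H-chromen-7-yl)oxy]pent-3-en-1-yl}-2,3-dihydro-4H-furo[3,2-c]pyran-4-one | CC1=CC2=C(C(=O)O1)C(C)(C)[C@H](CC/C(C)=C/COc3ccc4ccc(=O)oc4c3)O2 | intermediate
13 | caged cycloadduct: bridging lactone C5–CO–O–C8 across ring B, ring A fused at C5–C10, tetrahydrofuran bridge C3–O–C6, C6=C7 enol ether | O=C1O[C@]2(C)C=C3O[C@H]4CC[C@@](C)([C@@H]2COc5ccc6ccc(=O)oc6c5)[C@@]13C4(C)C | intermediate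
14 | hydroxy keto lactone: 13 with the enol ether hydrolysed (C6 ketone, C7H2, free 3-hydroxyl; not isolated) | O=C1O[C@]2(C)CC(=O)[C@@]1(C(C)(C)[C@@H](O)CC3)[C@]3(C)[C@@H]2COc4ccc5ccc(=O)oc5c4 | intermediate
15 | β-keto acid: 5-carboxy derivative of 16, CO2H cis to the C10 methyl (not isolated) | O=C1C=C(C)[C@@H](COc3ccc4ccc(=O)oc4c3)[C@]2(C)CC[C@H](O)C(C)(C)[C@]12C(O)=O | intermediate
16 | 7-{[(1R,4aS,6S,8aS)-6-hydroxy-2,5,5,8a-tetramethyl-4-oxo-1,4,4a,5,6,7,8,8a-octahydronaphthalen-1-yl]methoxy}-2H-chromen-2-one | O=C1C=C(C)[C@@H](COc3ccc4ccc(=O)oc4c3)[C@]2(C)CC[C@H](O)C(C)(C)[C@@H]12 | intermediate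
17 | 7-{[(1R,4aS,8aS)-2,5,5,8a-tetramethyl-4,6-dioxo-1,4,4a,5,6,7,8,8a-octahydronaphthalen-1-yl]methoxy}-2H-chromen-2-one | O=C1C=C(C)[C@@H](COc3ccc4ccc(=O)oc4c3)[C@]2(C)CCC(=O)C(C)(C)[C@@H]12 | intermediate
18 | 7-{[(1R,4S,4aS,8aS)-4-hydroxy-2,5,5,8a-tetramethyl-6-oxo-1,4,4a,5,6,7,8,8a-octahydronaphthalen-1-yl]methoxy}-2H-chromen-2-one | O[C@H]1C=C(C)[C@@H](COc2ccc3ccc(=O)oc3c2)[C@]2(C)CCC(=O)C(C)(C)[C@@H]12 | intermediate
19 | 7-{[(1R,4R,4aS,8aS)-4-acetoxy-2,5,5,8a-tetramethyl-6-oxo-1,4,4a,5,6,7,8,8a-octahydronaphthalen-1-yl]methoxy}-2H-chromen-2-one | CC(=O)O[C@@H]1C=C(C)[C@@H](COc2ccc3ccc(=O)oc3c2)[C@]2(C)CCC(=O)C(C)(C)[C@@H]12 | target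

**Step count and risks**

Total step count: 12. Longest linear sequence: 11 steps (steps 2–12, from 4-hydroxy-6-methyl-2H-pyran-2-one); step 1 is a one-step branch.

Steps most likely to fail:

Step 8. The cycloaddition may be too slow, because the closing C5–C10 bond joins a carbon with a quaternary neighbour to a carbon that becomes quaternary; aromatic Claisen rearrangement of the allyl aryl ether or decomposition could then compete at the temperature required. Fallback (leaves 10, rejoins at 17): the temporary ring is abandoned and the tether is left free. Reduction of 10 with the enantiomeric (S)-2-methyl-CBS-oxazaborolidine and catecholborane should give the (3R)-alcohol F1. Silylation (Et3SiCl, imidazole, DMF) gives the triethylsilyl ether F2. Heating F2 (PhMe, 160 °C) should let the flexible tether react through a chair with the silyloxy group equatorial, which leads to the same C9/C10 configuration. The bridged lactone cycloadduct F3 now loses CO2 by retro-[4+2], which is allowed because no bridged enol ether is present, to give the methoxydiene F4; any minor diastereomer is removed here. Aqueous HCl in THF should hydrolyse the enol ether and the silyl ether to the C3-epimeric hydroxy enone F5 (C5 protonated as in step 9), and Dess–Martin oxidation of F5 gives 17.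

Step 12. The allyl cation may lose a proton to give dienes, or the double bond may migrate, faster than acetic acid is captured at C6. Fallback (leaves 18, rejoins at 19): SN2 inversion instead of ionisation. Mitsunobu reaction of 18 (PPh3, diisopropyl azodicarboxylate, HCO2H, PhMe, 0 → 25 °C) should give the inverted 6-formate F6. KHCO3 in MeOH removes the formyl group to give the equatorial 6-alcohol F7, and Ac2O/pyridine/DMAP gives 19.

Step 5. The base may deprotonate the vinylogous pyrone methyl group in competition with the ketone, or the enolate may attack the coumarin lactone. Fallback (leaves 6, rejoins at 10): a dianion strategy in which the pyrone is masked as its pyronate. Claisen rearrangement of 6 without methylation gives the enol 7, which is isolated. Wacker-type oxidative cyclisation (PdCl2 cat., CuCl cat., O2, DMF/H2O) should give the cyclic hemiketal F8, the ring tautomer of the hydroxypyronyl methyl ketone. LiN(iPr)2 (2.2 equiv, THF, −78 °C) opens F8 to the pyronate–ketone enolate dianion, in which the anionic ring no longer offers an acidic methyl group, and alkylation with 3 gives the hemiketal F9. O-Methylation (Me2SO4, K2CO3, acetone) returns 10.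

**Further compounds**

F1 | step 8 | 3-{(3R,6E)-3-hydroxy-2,6-dimethyl-8-[(2-oxo-2H-chromen-7-yl)oxy]oct-6-en-2-yl}-4-methoxy-6-methyl-2H-pyran-2-one | COC1=C(C(C)(C)[C@H](O)CC/C(C)=C/COc2ccc3ccc(=O)oc3c2)C(=O)OC(C)=C1
F2 | step 8 | triethylsilyl ether of F1 | COC1=C(C(C)(C)[C@H](O[Si](CC)(CC)CC)CC/C(C)=C/COc2ccc3ccc(=O)oc3c2)C(=O)OC(C)=C1
F3 | step 8 | bridged lactone cycloadduct of F2 (one of two bridged diastereomers, both give F4; not isolated) | O=C1O[C@]2(C)C=C(OC)[C@@]1(C(C)(C)[C@H](O[Si](CC)(CC)CC)CC3)[C@]3(C)[C@@H]2COc4ccc5ccc(=O)oc5c4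
F4 | step 8 | 6-methoxy-5,7-diene (ring B) with 3-triethylsilyloxy group | COC1=C2C(C)(C)[C@H](O[Si](CC)(CC)CC)CC[C@@]2(C)[C@H](COc3ccc4ccc(=O)oc4c3)C(C)=C1
F5 | step 8 | 7-{[(1R,4aS,6R,8aS)-6-hydroxy-2,5,5,8a-tetramethyl-4-oxo-1,4,4a,5,6,7,8,8a-octahydronaphthalen-1-yl]methoxy}-2H-chromen-2-one | O=C1C=C(C)[C@@H](COc3ccc4ccc(=O)oc4c3)[C@]2(C)CC[C@@H](O)C(C)(C)[C@@H]12
F6 | step 12 | 6-formate with the configuration of 19 at C6 | O=CO[C@@H]1C=C(C)[C@@H](COc2ccc3ccc(=O)oc3c2)[C@]2(C)CCC(=O)C(C)(C)[C@@H]12
F7 | step 12 | 7-{[(1R,4R,4aS,8aS)-4-hydroxy-2,5,5,8a-tetramethyl-6-oxo-1,4,4a,5,6,7,8,8a-octahydronaphthalen-1-yl]methoxy}-2H-chromen-2-one | O[C@@H]1C=C(C)[C@@H](COc2ccc3ccc(=O)oc3c2)[C@]2(C)CCC(=O)C(C)(C)[C@@H]12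
F8 | step 5 | 2-hydroxy-2,3,3,6-tetramethyl-2,3-dihydro-4H-furo[3,2-c]pyran-4-one | CC1=CC2=C(C(=O)O1)C(C)(C)C(C)(O)O2
F9 | step 5 | 2-hydroxy-3,3,6-trimethyl-2-{(3E)-3-methyl-5-[(2-oxo-2H-chromen-7-yl)oxy]pent-3-en-1-yl}-2,3-dihydro-4H-furo[3,2-c]pyran-4-one | CC1=CC2=C(C(=O)O1)C(C)(C)C(O)(CC/C(C)=C/COc3ccc4ccc(=O)oc4c3)O2
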